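**Retrosynthetic overview**
- Target ⇐ global desilylation of its hexa-TIPS ether ⇐ Suzuki–Miyaura union of a cis-7-chlorobenzodioxane core (rings B, C, D) with an E-styrylboronate (ring A); the stilbene is made only after the photochemistry.
- Key disconnection: the O-1–C-2 and C-3–H bonds of the dioxane, made together in a photoredox radical-cation 6-endo cyclisation of an ortho-hydroxyaryl enol ether; a chiral counter-anion sets C-2 and anti hydrogen-atom transfer sets C-3 (cis).
- Enol ether ⇐ Heck arylation (ring C bromide) of an α-aryloxystyrene ⇐ Markovnikov hydrophenoxylation of the ring D arylacetylene by a mono-MOM 4-chlorocatechol, which fixes which oxygen meets which carbon.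
- Rings A and D come from resorcinol (silylation, C–H borylation/bromination, Sonogashira), rings B and C from catechol; the 1,4-dioxane ring is the only ring formed (step 10).

Assumption: benzodioxine locants are chosen so that O-1 is bonded to C-2 (the carbon bearing the 3,4-dioxygenated ring) and the chloro or styryl group sits at C-7 (para to O-4); with these locants the target SMILES reads as (2R,3S), which is the cis isomer. TIPS = triisopropylsilyl, MOM = methoxymethyl.

**Step 1**
Reactants: 1 resorcinol (benzene-1,3-diol)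
Product: 2 1,3-bis(triisopropylsilyloxy)benzene
Conditions: TIPSCl (2.3 equiv), imidazole (5 equiv), DMF, rt → 40 °C
Reagents that add atoms: triisopropylsilyl chloride CC(C)[Si](Cl)(C(C)C)C(C)C
Why: Imidazole-promoted silyl ether formation on both phenols; the bulky TIPS ethers shield the positions next to oxygen in the borylation and are removed only in the last step.

**Step 2**
Reactants: 2 1,3-bis(triisopropylsilyloxy)benzene
Product: 4 1-bromo-3,5-bis(triisopropylsilyloxy)benzene, via arylboronate 3 (not isolated)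
Conditions: B2pin2 (1.0 equiv), [Ir(OMe)(cod)]2 (1.5 mol %), dtbpy (3 mol %), THF, 80 °C; then CuBr2 (3 equiv), MeOH/THF/H2O, 80 °C
Reagents that add atoms: bis(pinacolato)diboron CC1(C)OB(OC1(C)C)B1OC(C)(C)C(C)(C)O1 (boron of 3); CuBr2 Br[Cu]Br (bromine of 4)
Why: Sterically governed iridium-catalysed aromatic C–H borylation touches only C-5 of a 1,3-disubstituted arene, and copper-mediated bromodeboronation (Hartwig meta-halogenation sequence) gives the 1,3,5-pattern that electrophilic bromination of resorcinol cannot give.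

**Step 3**
Reactants: 4 1-bromo-3,5-bis(triisopropylsilyloxy)benzene; 5 trimethylsilylacetylene
Product: 7 1-ethynyl-3,5-bis(triisopropylsilyloxy)benzene, via silylalkyne 6 (not isolated)
Conditions: PdCl2(PPh3)2 (2 mol %), CuI (4 mol %), Et3N, 70 °C; then K2CO3 (0.2 equiv), MeOH/THF, 0 °C → rt, 30 min
Reagents that add atoms: none
Why: Sonogashira coupling followed by brief carbonate methanolysis of the alkynyl C–Si bond, which is much faster than attack on the hindered aryl OTIPS groups.

**Step 4**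
Reactants: 8 catechol (benzene-1,2-diol)
Product: 10 4-bromo-1,2-bis(triisopropylsilyloxy)benzene, via 4-bromocatechol 9 (not isolated)
Conditions: NBS (1.0 equiv), DMF, −20 → 0 °C; then imidazole (5 equiv), TIPSCl (2.5 equiv), rt → 40 °C
Reagents that add atoms: N-bromosuccinimide O=C1CCC(=O)N1Br; triisopropylsilyl chloride CC(C)[Si](Cl)(C(C)C)C(C)C
Why: Electrophilic aromatic bromination by NBS in DMF goes para to a hydroxyl, and the crude bromocatechol is silylated in the same pot.

**Step 5**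
Reactants: 8 catechol (3 equiv, excess recovered)
Product: 11 2-(methoxymethoxy)phenol
Conditions: MOMCl (1.0 equiv), iPr2NEt (1.2 equiv), CH2Cl2, 0 °C → rt
Reagents that add atoms: chloromethyl methyl ether COCCl
Why: Base-mediated mono-O-alkylation (Williamson type) kept at the mono stage by excess catechol; unlike an acyl or silyl group, MOM cannot migrate to the neighbouring oxygen, so the two oxygens stay distinguished.

**Step 6**
Reactants: 11 2-(methoxymethoxy)phenol
Product: 12 4-chloro-2-(methoxymethoxy)phenol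
Conditions: NCS (1.05 equiv), MeCN, 0 °C → rt; minor ortho isomer removed by chromatography
Reagents that add atoms: N-chlorosuccinimide O=C1CCC(=O)N1Cl
Why: Electrophilic aromatic chlorination goes para to the free hydroxyl (the stronger donor), so the free OH (later O-4) is para to chlorine and the MOM-bearing oxygen (later O-1) is meta.

**Step 7**
Reactants: 12 4-chloro-2-(methoxymethoxy)phenol; 7 1-ethynyl-3,5-bis(triisopropylsilyloxy)benzene (1.2 equiv)
Product: 13 4-chloro-2-(methoxymethoxy)phenyl 1-[3,5-bis(triisopropylsilyloxy)phenyl]ethenyl ether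
Conditions: Ph3PAuNTf2 (3 mol %), toluene, 50 °C; Et3N-deactivated silica
Reagents that add atoms: none
Why: Markovnikov hydrophenoxylation of a terminal arylalkyne by cationic monovalent gold: the phenol adds to the internal carbon of the π-activated alkyne, which ties the free oxygen of 12 to the carbon carrying ring D without regiochemical ambiguity.

**Step 8**
Reactants: 13 4-chloro-2-(methoxymethoxy)phenyl 1-[3,5-bis(triisopropylsilyloxy)phenyl]ethenyl ether; 10 4-bromo-1,2-bis(triisopropylsilyloxy)benzene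
Product: 14 4-chloro-2-(methoxymethoxy)phenyl (E/Z)-2-[3,4-bis(triisopropylsilyloxy)phenyl]-1-[3,5-bis(triisopropylsilyloxy)phenyl]ethenyl ether
Conditions: Pd(OAc)2 (5 mol %), P(o-tol)3 (10 mol %), Et3N (3 equiv), DMF, 100 °C
Reagents that add atoms: none
Why: Mizoroki–Heck arylation of the 1,1-disubstituted alkene at its CH2 terminus followed by β-hydride elimination (as with 1,1-diarylethylenes) gives the trisubstituted enol ether; the aryl C–Cl bond is inert to Pd/P(o-tol)3 and the E/Z ratio does not matter later.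

**Step 9**
Reactants: 14 4-chloro-2-(methoxymethoxy)phenyl (E/Z)-2-[3,4-bis(triisopropylsilyloxy)phenyl]-1-[3,5-bis(triisopropylsilyloxy)phenyl]ethenyl ether
Product: 16 5-chloro-2-{(E/Z)-2-[3,4-bis(triisopropylsilyloxy)phenyl]-1-[3,5-bis(triisopropylsilyloxy)phenyl]ethenyloxy}phenol, via trimethylsilyl ether 15 (not isolated)
Conditions: TMSOTf (2 equiv), 2,2′-bipyridyl (3 equiv), MeCN/CH2Cl2, 0 °C → rt; then H2O; used promptly
Reagents that add atoms: trimethylsilyl trifluoromethanesulfonate C[Si](C)(C)OS(=O)(=O)C(F)(F)F (silyl group of 15)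
Why: Non-protic cleavage of an aryl MOM ether by TMSOTf/2,2′-bipyridyl through the aryl trimethylsilyl ether, hydrolysed on work-up; it spares the acid-sensitive enol ether and the aryl OTIPS groups.

**Step 10 (key step)**
Reactants: 16 5-chloro-2-{(E/Z)-2-[3,4-bis(triisopropylsilyloxy)phenyl]-1-[3,5-bis(triisopropylsilyloxy)phenyl]ethenyloxy}phenol
Product: 17 (2R,3S)-7-chloro-2-[3,4-bis(triisopropylsilyloxy)phenyl]-3-[3,5-bis(triisopropylsilyloxy)phenyl]-2,3-dihydro-1,4-benzodioxine (cis)
Conditions: 9-mesityl-3,6-di-tert-butyl-10-phenylacridinium salt of a chiral BINOL-derived imidodiphosphorimidate (IDPi) anion (3 mol %, antipode chosen by screening), bis(4-methoxyphenyl) disulfide (10 mol %), toluene/CH2Cl2, 450 nm LEDs, −40 °C, degassed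
Reagents that add atoms: none
Why: Proposed new method: the excited acridinium oxidises the electron-rich aryl enol ether to its radical cation (alkene geometry is lost there), the ortho-phenol adds 6-endo to the β-carbon C-2 (the less substituted, p-siloxybenzylic terminus, the anti-Markovnikov site as in acridinium/thiol hydroetherification of alkenols and in trapping of enol ether radical cations) while hydrogen-bonded to the chiral counter-anion, which selects the face and sets C-2 as R, and the resulting tertiary α-aryloxy benzylic radical at C-3 takes a hydrogen atom from the arenethiol on the face anti to the pseudo-axial C-2 aryl group, which sets C-3 as S and gives the kinetic cis-diaryl product; closest known reaction types are Nicewicz anti-Markovnikov alkene hydroetherification and counter-anion-directed photoredox radical-cation catalysis.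

**Step 11**
Reactants: 7 1-ethynyl-3,5-bis(triisopropylsilyloxy)benzene (1.3 equiv); 17 (2R,3S)-7-chloro-2-[3,4-bis(triisopropylsilyloxy)phenyl]-3-[3,5-bis(triisopropylsilyloxy)phenyl]-2,3-dihydro-1,4-benzodioxine
Product: 19 (2R,3S)-2-[3,4-bis(triisopropylsilyloxy)phenyl]-3-[3,5-bis(triisopropylsilyloxy)phenyl]-7-{(E)-2-[3,5-bis(triisopropylsilyloxy)phenyl]ethenyl}-2,3-dihydro-1,4-benzodioxine, via alkenylboronate 18 (not isolated)
Conditions: HBpin (1.4 equiv), Cp2Zr(H)Cl (5 mol %), Et3N (10 mol %), 60 °C; then 17, Pd(OAc)2 (3 mol %), SPhos (6 mol %), K3PO4 (3 equiv), toluene/H2O, 90 °C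
Reagents that add atoms: pinacolborane [H]B1OC(C)(C)C(C)(C)O1 (boron of 18)
Why: Zirconocene-catalysed syn-hydroboration gives the E-alkenylboronate and Suzuki–Miyaura coupling at the electron-rich aryl chloride (SPhos) retains the E geometry; with every phenol silylated there is no quinone-methide pathway, so C-2 and C-3 are untouched.

**Step 12**
Reactants: 19 (2R,3S)-2-[3,4-bis(triisopropylsilyloxy)phenyl]-3-[3,5-bis(triisopropylsilyloxy)phenyl]-7-{(E)-2-[3,5-bis(triisopropylsilyloxy)phenyl]ethenyl}-2,3-dihydro-1,4-benzodioxine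
Product: 20 4-[(2R,3S)-3-(3,5-dihydroxyphenyl)-7-[(E)-2-(3,5-dihydroxyphenyl)ethenyl]-2,3-dihydro-1,4-benzodioxin-2-yl]benzene-1,2-diol (target)
Conditions: HF·pyridine (excess), pyridine/THF, 0 °C → rt; pH 6–7 buffer work-up
Reagents that add atoms: none
Why: Fluoride-mediated desilylation under buffered, weakly acidic conditions removes all six silyl groups without forming the para-phenoxide of ring C, whose quinone-methide ring opening would epimerise the cis isomer to trans.

**Compound list**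
1 | resorcinol | Oc1cccc(O)c1 | starting material
2 | 1,3-bis(triisopropylsilyloxy)benzene | CC(C)[Si](C(C)C)(C(C)C)Oc1cccc(O[Si](C(C)C)(C(C)C)C(C)C)c1 | intermediate
3 | 2-[3,5-bis(triisopropylsilyloxy)phenyl]-4,4,5,5-tetramethyl-1,3,2-dioxaborolane | CC(C)[Si](C(C)C)(C(C)C)Oc1cc(O[Si](C(C)C)(C(C)C)C(C)C)cc(B2OC(C)(C)C(C)(C)O2)c1 | intermediate (not isolated)
4 | 1-bromo-3,5-bis(triisopropylsilyloxy)benzene | CC(C)[Si](C(C)C)(C(C)C)Oc1cc(Br)cc(O[Si](C(C)C)(C(C)C)C(C)C)c1 | intermediate
5 | trimethylsilylacetylene | C#C[Si](C)(C)C | starting material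
6 | 1-[(trimethylsilyl)ethynyl]-3,5-bis(triisopropylsilyloxy)benzene | CC(C)[Si](C(C)C)(C(C)C)Oc1cc(C#C[Si](C)(C)C)cc(O[Si](C(C)C)(C(C)C)C(C)C)c1 | intermediate (not isolated)
7 | 1-ethynyl-3,5-bis(triisopropylsilyloxy)benzene | C#Cc1cc(O[Si](C(C)C)(C(C)C)C(C)C)cc(O[Si](C(C)C)(C(C)C)C(C)C)c1 | intermediate
8 | catechol | Oc1ccccc1O | starting material
9 | 4-bromocatechol | Oc1ccc(Br)cc1O | intermediate (not isolated)
10 | 4-bromo-1,2-bis(triisopropylsilyloxy)benzene | CC(C)[Si](C(C)C)(C(C)C)Oc1ccc(Br)cc1O[Si](C(C)C)(C(C)C)C(C)C | intermediate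
11 | 2-(methoxymethoxy)phenol | COCOc1ccccc1O | intermediate
12 | 4-chloro-2-(methoxymethoxy)phenol | COCOc1cc(Cl)ccc1O | intermediate
13 | 4-chloro-2-(methoxymethoxy)phenyl 1-[3,5-bis(triisopropylsilyloxy)phenyl]ethenyl ether | C=C(Oc1ccc(Cl)cc1OCOC)c1cc(O[Si](C(C)C)(C(C)C)C(C)C)cc(O[Si](C(C)C)(C(C)C)C(C)C)c1 | intermediate
14 | 4-chloro-2-(methoxymethoxy)phenyl (E/Z)-2-[3,4-bis(triisopropylsilyloxy)phenyl]-1-[3,5-bis(triisopropylsilyloxy)phenyl]ethenyl ether (E/Z mixture) | COCOc1cc(Cl)ccc1OC(=Cc1ccc(O[Si](C(C)C)(C(C)C)C(C)C)c(O[Si](C(C)C)(C(C)C)C(C)C)c1)c1cc(O[Si](C(C)C)(C(C)C)C(C)C)cc(O[Si](C(C)C)(C(C)C)C(C)C)c1 | intermediate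
15 | trimethylsilyl ether of 16 (E/Z mixture) | C[Si](C)(C)Oc1cc(Cl)ccc1OC(=Cc1ccc(O[Si](C(C)C)(C(C)C)C(C)C)c(O[Si](C(C)C)(C(C)C)C(C)C)c1)c1cc(O[Si](C(C)C)(C(C)C)C(C)C)cc(O[Si](C(C)C)(C(C)C)C(C)C)c1 | intermediate (not isolated)
16 | 5-chloro-2-{(E/Z)-2-[3,4-bis(triisopropylsilyloxy)phenyl]-1-[3,5-bis(triisopropylsilyloxy)phenyl]ethenyloxy}phenol (E/Z mixture) | Oc1cc(Cl)ccc1OC(=Cc1ccc(O[Si](C(C)C)(C(C)C)C(C)C)c(O[Si](C(C)C)(C(C)C)C(C)C)c1)c1cc(O[Si](C(C)C)(C(C)C)C(C)C)cc(O[Si](C(C)C)(C(C)C)C(C)C)c1 | intermediate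
17 | (2R,3S)-7-chloro-2-[3,4-bis(triisopropylsilyloxy)phenyl]-3-[3,5-bis(triisopropylsilyloxy)phenyl]-2,3-dihydro-1,4-benzodioxine (cis) | Clc1ccc2c(c1)O[C@H](c1ccc(O[Si](C(C)C)(C(C)C)C(C)C)c(O[Si](C(C)C)(C(C)C)C(C)C)c1)[C@H](c1cc(O[Si](C(C)C)(C(C)C)C(C)C)cc(O[Si](C(C)C)(C(C)C)C(C)C)c1)O2 | intermediate
18 | 2-{(E)-2-[3,5-bis(triisopropylsilyloxy)phenyl]ethenyl}-4,4,5,5-tetramethyl-1,3,2-dioxaborolane | CC1(C)OB(/C=C/c2cc(O[Si](C(C)C)(C(C)C)C(C)C)cc(O[Si](C(C)C)(C(C)C)C(C)C)c2)OC1(C)C | intermediate (not isolated)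
19 | (2R,3S)-2-[3,4-bis(triisopropylsilyloxy)phenyl]-3-[3,5-bis(triisopropylsilyloxy)phenyl]-7-{(E)-2-[3,5-bis(triisopropylsilyloxy)phenyl]ethenyl}-2,3-dihydro-1,4-benzodioxine (cis) | CC(C)[Si](C(C)C)(C(C)C)Oc1cc(O[Si](C(C)C)(C(C)C)C(C)C)cc(/C=C/c2ccc3c(c2)O[C@H](c2ccc(O[Si](C(C)C)(C(C)C)C(C)C)c(O[Si](C(C)C)(C(C)C)C(C)C)c2)[C@H](c2cc(O[Si](C(C)C)(C(C)C)C(C)C)cc(O[Si](C(C)C)(C(C)C)C(C)C)c2)O3)c1 | intermediate
20 | 4-[(2R,3S)-3-(3,5-dihydroxyphenyl)-7-[(E)-2-(3,5-dihydroxyphenyl)ethenyl]-2,3-dihydro-1,4-benzodioxin-2-yl]benzene-1,2-diol (cis; CNP0283264.2) | Oc1cc(O)cc(/C=C/c2ccc3c(c2)O[C@H](c2ccc(O)c(O)c2)[C@H](c2cc(O)cc(O)c2)O3)c1 | target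

**Totals**
Total step count: 12. Longest linear sequence: 9 steps (1, 2, 3, 7, 8, 9, 10, 11, 12, from resorcinol).

**Three steps most likely to fail, each with a fallback**

Step 10 (enantioselective radical-cation cyclisation; the enantioselectivity, the cis:trans ratio and 6-endo versus 5-exo ketal formation are all untested). The fallback sets out from 16 and comes back at 17. The same radical-cation C–O cyclisation is run oxidatively with 9-mesityl-10-methylacridinium tetrafluoroborate and Co(dmgH)2(py)Cl under blue light in MeCN, with loss of H2. This gives the fully unsaturated 7-chloro-2-[3,4-bis(triisopropylsilyloxy)phenyl]-3-[3,5-bis(triisopropylsilyloxy)phenyl]-1,4-benzodioxine F1. F1 is then hydrogenated with a chiral cationic iridium N,P catalyst such as [Ir(cod)(PHOX)]BArF under H2 (50 bar). Syn addition of H2 to the tetrasubstituted alkene gives only the cis isomer, and the ligand antipode selects (2R,3S)-17.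

Step 7 (gold-catalysed addition of a phenol to a terminal alkyne; over-addition to a ketal or C-alkenylation of the phenol may compete). The fallback sets out from 12 and bromide 4 and comes back at 13. Iridium-catalysed transfer vinylation of 12 with vinyl acetate ([Ir(cod)Cl]2, Na2CO3, toluene, 100 °C) gives 4-chloro-2-(methoxymethoxy)phenyl vinyl ether F2. Branched-selective Heck arylation of F2 with 4 under the cationic manifold (Pd(OAc)2, dppp, Et3N, DMSO, 115 °C) places ring D on the oxygen-bearing carbon and gives 13.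

Step 8 (Heck reaction between an electron-rich aryl bromide and an electron-rich, acid-sensitive 1,1-disubstituted enol ether). The fallback sets out from 13 and 10 and comes back at 14. NBS followed by Et3N (CH2Cl2, −78 °C → rt) converts 13 into 4-chloro-2-(methoxymethoxy)phenyl (E/Z)-2-bromo-1-[3,5-bis(triisopropylsilyloxy)phenyl]ethenyl ether F3. Bromide 10 is converted by Miyaura borylation (B2pin2, PdCl2(dppf), KOAc, dioxane, 80 °C) into 2-[3,4-bis(triisopropylsilyloxy)phenyl]-4,4,5,5-tetramethyl-1,3,2-dioxaborolane F4. Suzuki–Miyaura coupling of F3 with F4 (Pd(PPh3)4, K3PO4, toluene/H2O, 70 °C) gives 14, because the alkenyl C–Br bond reacts before the aryl C–Cl bond.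

**Further compounds**
F1 | step 10 | 7-chloro-2-[3,4-bis(triisopropylsilyloxy)phenyl]-3-[3,5-bis(triisopropylsilyloxy)phenyl]-1,4-benzodioxine | Clc1ccc2c(c1)OC(c1ccc(O[Si](C(C)C)(C(C)C)C(C)C)c(O[Si](C(C)C)(C(C)C)C(C)C)c1)=C(c1cc(O[Si](C(C)C)(C(C)C)C(C)C)cc(O[Si](C(C)C)(C(C)C)C(C)C)c1)O2
F2 | step 7 | 4-chloro-2-(methoxymethoxy)phenyl vinyl ether | C=COc1ccc(Cl)cc1OCOC
F3 | step 8 | 4-chloro-2-(methoxymethoxy)phenyl (E/Z)-2-bromo-1-[3,5-bis(triisopropylsilyloxy)phenyl]ethenyl ether | BrC=C(Oc1ccc(Cl)cc1OCOC)c1cc(O[Si](C(C)C)(C(C)C)C(C)C)cc(O[Si](C(C)C)(C(C)C)C(C)C)c1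
F4 | step 8 | 2-[3,4-bis(triisopropylsilyloxy)phenyl]-4,4,5,5-tetramethyl-1,3,2-dioxaborolane | CC1(C)OB(c2ccc(O[Si](C(C)C)(C(C)C)C(C)C)c(O[Si](C(C)C)(C(C)C)C(C)C)c2)OC1(C)C
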